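The target is disconnected to a symmetric trimer, because ring A (the 6,6-dimethyl triketone ring) and ring C (the methylphloroglucinol ring) carry the same sequence around the ring, starting at the CH2-bearing carbon: C–O, C–CH3, C–O, C–butanoyl, C–O. Both rings are therefore built in one operation from two identical 4-benzyloxy-5-methyl-2-pyrones tied through CH2CH2 arms to C-3 and C-5 of the O-benzylated butyrophenone ring B. Benzyloxide opens both lactones, and each ketone α-CH2 closes onto the freed ester carbon, so two lactones become two benzenoid rings. Butanoylation of both rings, one dearomative C-methylation with ring B still masked, and hydrogenolysis finish the synthesis.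

Key step: step 10

Remark (stereochemistry): the target has no stereocentre and is achiral, so no stereocontrol is needed; ring A is written as one enol tautomer of a freely tautomerising triketone.
Remark (design): the skeletons of precursor 18 and product 20 map atom by atom onto the target and are used unchanged. Two design choices protect them: the lactone-opening alkoxide is benzyloxide, the same alkoxide as the 4-O-benzyl groups, so that alkoxide exchange at C-4 cannot scramble the ethers; and the dearomative methylation is run while ring B is still fully benzylated, so that ring B cannot be alkylated and the CH2 bridges cannot exchange in base.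

Step 1
Reactants: 1 3-methylpentane-2,4-dione
Product: 3 4-methyl-3,5-dioxohexanoic acid, via dilithium dianion 2 (not isolated)
Conditions: LDA (commercial, 2.2 equiv), THF, −78 → 0 °C; CO2 (gas), −78 °C → rt; cold 2 M HCl
Reagents that add atoms: carbon dioxide, O=C=O
Why: Carboxylation of a β-diketone 1,3-dianion: the second deprotonation takes place at a terminal methyl group and this more basic carbanion, not the stabilised central one, adds to CO2, so the chain is extended at one end only; the methine centre of 3 is a freely epimerising β-dicarbonyl carbon and disappears in step 2.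

Step 2
Reactants: 3 4-methyl-3,5-dioxohexanoic acid
Product: 5 4-hydroxy-5,6-dimethyl-2H-pyran-2-one, via mixed trifluoroacetic anhydride 4 (not isolated)
Conditions: TFAA (1.3 equiv), CH2Cl2, 0 °C → rt; H2O
Reagents that add atoms: none
Why: Mixed-anhydride enol lactonisation: TFAA activates the carboxyl group, the enol oxygen of the 5-ketone closes the six-membered lactone, and enolisation of the 3-ketone gives the stable 4-hydroxy-2-pyrone, which removes the only stereocentre.

Step 3
Reactants: 5 4-hydroxy-5,6-dimethyl-2H-pyran-2-one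
Product: 6 4-(benzyloxy)-5,6-dimethyl-2H-pyran-2-one
Conditions: BnOH (1.2 equiv), PPh3, DIAD, THF, 0 °C → rt
Reagents that add atoms: benzyl alcohol, OCc1ccccc1
Why: Mitsunobu etherification: the 4-hydroxy-2-pyrone is a vinylogous carboxylic acid and is alkylated on the 4-oxygen by the benzyloxyphosphonium ion, which avoids the C-3 benzylation that a benzyl halide and base can cause.

Step 4
Reactants: 7 phloroglucinol; 8 butyryl chloride
Product: 9 1-(2,4,6-trihydroxyphenyl)butan-1-one
Conditions: AlCl3 (3.5 equiv), PhNO2–CH2Cl2, 0 → 40 °C; ice, HCl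
Reagents that add atoms: butyryl chloride (8), CCCC(=O)Cl
Why: Friedel–Crafts acylation: phloroglucinol is acylated once because the aluminium-chelated o-hydroxy ketone that forms is deactivated toward a second acylation.

Step 5
Reactants: 9 1-(2,4,6-trihydroxyphenyl)butan-1-one
Product: 11 5-butanoyl-2,4,6-trihydroxybenzene-1,3-dicarbaldehyde, via bis(α-chloro ether) 10 (not isolated)
Conditions: Cl2CHOMe (5 equiv), TiCl4 (6 equiv), CH2Cl2, 0 °C → rt; 1 M HCl, rt
Reagents that add atoms: dichloromethyl methyl ether, COC(Cl)Cl; water, O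
Why: Rieche formylation: each of the two remaining ring carbons is flanked by two titanium phenoxide oxygens and attacks the chloro(methoxy)carbenium ion, and hydrolysis of the two α-chloro ether groups on work-up should release both aldehydes.

Step 6
Reactants: 11 5-butanoyl-2,4,6-trihydroxybenzene-1,3-dicarbaldehyde; 12 benzyl bromide
Product: 13 2,4,6-tris(benzyloxy)-5-butanoylbenzene-1,3-dicarbaldehyde
Conditions: BnBr (3.6 equiv), K2CO3 (4 equiv), DMF, 60 °C
Reagents that add atoms: benzyl bromide (12), BrCc1ccccc1
Why: Williamson ether synthesis: every ring carbon is substituted, so the acidic phenoxides can react only on oxygen without loss of aromaticity, and carbonate in warm DMF is the usual way to benzylate hydroxyls held between two carbonyl groups.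

Step 7
Reactants: 13 2,4,6-tris(benzyloxy)-5-butanoylbenzene-1,3-dicarbaldehyde
Product: 14 1-[2,4,6-tris(benzyloxy)-3,5-bis(hydroxymethyl)phenyl]butan-1-one
Conditions: NaBH4 (1.0 equiv), THF–EtOH, −30 °C; aq. NH4Cl
Reagents that add atoms: none
Why: Chemoselective borohydride reduction: the two aldehydes are reduced at low temperature, while the butanoyl ketone, twisted out of the ring plane and shielded by two ortho benzyloxy groups, should be left untouched.

Step 8
Reactants: 14 1-[2,4,6-tris(benzyloxy)-3,5-bis(hydroxymethyl)phenyl]butan-1-one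
Product: 15 1-[2,4,6-tris(benzyloxy)-3,5-bis(bromomethyl)phenyl]butan-1-one
Conditions: PBr3 (0.8 equiv), pyridine (cat.), CH2Cl2, 0 °C; used without storage
Reagents that add atoms: phosphorus tribromide, BrP(Br)Br
Why: Alcohol-to-bromide exchange (SN2 on the bromophosphite ester): the electron-rich benzylic alcohols react fast at 0 °C, and a trace of pyridine buffers HBr so that the benzyl ethers survive.

Step 9
Reactants: 6 4-(benzyloxy)-5,6-dimethyl-2H-pyran-2-one (2.3 equiv); 15 1-[2,4,6-tris(benzyloxy)-3,5-bis(bromomethyl)phenyl]butan-1-one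
Product: 18 1-[2,4,6-tris(benzyloxy)-3,5-bis[2-(4-benzyloxy-5-methyl-2-oxo-2H-pyran-6-yl)ethyl]phenyl]butan-1-one, via lithiated pyrone 16 (not isolated), via mono-alkylated bromide 17 (not isolated)
Conditions: 6, LDA (commercial, 2.2 equiv), THF, −78 °C; then 15, THF–DMPU, −78 → −30 °C; aq. NH4Cl
Reagents that add atoms: none
Why: Vinylogous (lateral) enolate alkylation: LDA removes a proton from the 6-methyl group, whose anion is delocalised through C-5, C-3 and the lactone carbonyl (an anion on the 5-methyl group would not be), and this soft carbanion should displace both benzylic bromides by SN2 at its exocyclic carbon faster than it deprotonates or attacks the hindered di-ortho-substituted ketone.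

Step 10
Reactants: 18 1-[2,4,6-tris(benzyloxy)-3,5-bis[2-(4-benzyloxy-5-methyl-2-oxo-2H-pyran-6-yl)ethyl]phenyl]butan-1-one
Product: 20 1-[2,4,6-tris(benzyloxy)-3,5-bis[(4-benzyloxy-2,6-dihydroxy-3-methylphenyl)methyl]phenyl]butan-1-one, via ring-opened bis(keto benzyl ester) 19 (not isolated)
Conditions: BnONa (10 equiv, from NaH + BnOH), BnOH–THF (1:4), 0.02 M, 65 °C, argon; then 1 M HCl to pH 4
Reagents that add atoms: none
Why: Benzyloxide adds to the lactone carbonyl of each pyrone and opens it to the (E)-3-benzyloxy enoate benzyl ester 19, in which the former C-6 is a saturated ketone and the ring-derived alkene geometry keeps the ester next to the ketone chain; because the alkoxide is the same as the 4-O-benzyl group, addition–elimination at C-4 cannot exchange the ether. Enolate equilibration reaches the ketone α-methylene beside the ArCH2 carbon, which attacks the ester carbonyl, expels benzyloxide and, after enolisation, leaves the 5-benzyloxyresorcinol ring as its phenoxide, an irreversible aromatisation that should pull both arms through. Each of the two rings closes by a 6-(enolexo)-exo-trig Claisen (Dieckmann-type) condensation, and the closest known reaction is the alkoxide-induced isomerisation of 4-alkoxy-6-alkyl-2-pyrones to phloroglucinol monoethers, run here on two pyrones of one molecule. No stereocentre is formed, since the methine centre of 19 ends as an aromatic carbon. The step needs C-acylation from the methylene carbon only: the other acidic carbon (the methyl-bearing methine) could close only a four-membered ring, the pyrone has no C-3 acyl group so no six-membered aldol path exists, and the ring-B ketone sits meta to each arm and cannot reach it in an unstrained ring.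

Step 11
Reactants: 20 1-[2,4,6-tris(benzyloxy)-3,5-bis[(4-benzyloxy-2,6-dihydroxy-3-methylphenyl)methyl]phenyl]butan-1-one
Product: 22 1-[2,4,6-tris(benzyloxy)-3,5-bis[(4-benzyloxy-3-butanoyl-2,6-dihydroxy-5-methylphenyl)methyl]phenyl]butan-1-one, via bis(difluoroboron) chelate 21 (not isolated)
Conditions: (PrCO)2O (3 equiv), BF3·OEt2 (6 equiv), CH2Cl2, 0 °C → rt; then K2CO3, MeOH–H2O, rt
Reagents that add atoms: butanoic anhydride, CCCC(=O)OC(=O)CCC
Why: Friedel–Crafts acylation: the single unsubstituted carbon of each terminal ring lies ortho to one free hydroxyl and para to the other and should react with the BF3-activated anhydride at or below room temperature, the product being held as the deactivated boron chelate while aryl benzyl ethers tolerate BF3·OEt2 at this temperature, and basic methanol then frees the ketone and cleaves any aryl butanoate.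

Step 12
Reactants: 22 1-[2,4,6-tris(benzyloxy)-3,5-bis[(4-benzyloxy-3-butanoyl-2,6-dihydroxy-5-methylphenyl)methyl]phenyl]butan-1-one
Product: 23 1-[2,4,6-tris(benzyloxy)-3-[(4-benzyloxy-3-butanoyl-2,6-dihydroxy-5-methylphenyl)methyl]-5-[(4-benzyloxy-3-butanoyl-2-hydroxy-5,5-dimethyl-6-oxocyclohexa-1,3-dien-1-yl)methyl]phenyl]butan-1-one
Conditions: NaOMe (4.5 equiv), MeI (1.1 equiv), MeOH–THF, 0 °C → rt, stopped at partial conversion; dilute HCl; recovered 22 recycled
Reagents that add atoms: iodomethane, CI
Why: Dearomative C-methylation of an acylphloroglucinol (the usual entry to acylfilicinic acid rings): in methanol the hydrogen-bonded phenoxide reacts with MeI on carbon, and of the two ring carbons activated by both phenoxide oxygens the methyl-bearing one should be attacked because the other carries the bulky tris(benzyloxy)benzyl group, while ring B has no free hydroxyl and so can neither be alkylated nor take part in bridge exchange, and one equivalent of MeI at partial conversion favours the mono-methylated product, which is separated at this lipophilic stage.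

Step 13
Reactants: 23 (mono-methylated pentabenzyl ether, as named in step 12)
Product: 24 target CNP0086105.0, 2-butanoyl-4-[[3-butanoyl-5-[(3-butanoyl-2,4,6-trihydroxy-5-methylphenyl)methyl]-2,4,6-trihydroxyphenyl]methyl]-3,5-dihydroxy-6,6-dimethylcyclohexa-2,4-dien-1-one
Conditions: H2 (1 atm), 10% Pd/C, EtOAc–MeOH, rt
Reagents that add atoms: none
Why: Catalytic hydrogenolysis: the four aryl benzyl ethers and the enol benzyl ether should be cleaved under mild conditions, whereas the hydrogen-bonded aryl ketones and the enolised triketone ring are not reduced, and the freed enol tautomerises to the target.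

Compound list

1 | 3-methylpentane-2,4-dione | CC(=O)C(C)C(C)=O | starting material
2 | dilithium dianion of 1 (3-methyl-2,4-dioxopentane-1,3-diide) | [Li+].[Li+].[CH2-]C(=O)[C-](C)C(C)=O | intermediate
3 | 4-methyl-3,5-dioxohexanoic acid (methine centre unspecified, epimerising) | CC(=O)C(C)C(=O)CC(=O)O | intermediate
4 | 4-methyl-3,5-dioxohexanoic trifluoroacetic anhydride | CC(=O)C(C)C(=O)CC(=O)OC(=O)C(F)(F)F | intermediate
5 | 4-hydroxy-5,6-dimethyl-2H-pyran-2-one | CC1=C(C)C(O)=CC(=O)O1 | intermediate
6 | 4-(benzyloxy)-5,6-dimethyl-2H-pyran-2-one | CC1=C(C)C(OCc2ccccc2)=CC(=O)O1 | intermediate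
7 | phloroglucinol | Oc1cc(O)cc(O)c1 | starting material
8 | butyryl chloride | CCCC(=O)Cl | starting material
9 | 1-(2,4,6-trihydroxyphenyl)butan-1-one | CCCC(=O)c1c(O)cc(O)cc1O | intermediate
10 | 1-[3,5-bis[chloro(methoxy)methyl]-2,4,6-trihydroxyphenyl]butan-1-one (both centres unspecified) | CCCC(=O)c1c(O)c(C(Cl)OC)c(O)c(C(Cl)OC)c1O | intermediate
11 | 5-butanoyl-2,4,6-trihydroxybenzene-1,3-dicarbaldehyde | CCCC(=O)c1c(O)c(C=O)c(O)c(C=O)c1O | intermediate
12 | benzyl bromide | BrCc1ccccc1 | starting material
13 | 2,4,6-tris(benzyloxy)-5-butanoylbenzene-1,3-dicarbaldehyde | CCCC(=O)c1c(OCc2ccccc2)c(C=O)c(OCc2ccccc2)c(C=O)c1OCc1ccccc1 | intermediate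
14 | 1-[2,4,6-tris(benzyloxy)-3,5-bis(hydroxymethyl)phenyl]butan-1-one | CCCC(=O)c1c(OCc2ccccc2)c(CO)c(OCc2ccccc2)c(CO)c1OCc1ccccc1 | intermediate
15 | 1-[2,4,6-tris(benzyloxy)-3,5-bis(bromomethyl)phenyl]butan-1-one | CCCC(=O)c1c(OCc2ccccc2)c(CBr)c(OCc2ccccc2)c(CBr)c1OCc1ccccc1 | intermediate
16 | lithium (4-benzyloxy-5-methyl-2-oxo-2H-pyran-6-yl)methanide | [Li+].[CH2-]C1=C(C)C(OCc2ccccc2)=CC(=O)O1 | intermediate
17 | 1-[2,4,6-tris(benzyloxy)-3-(bromomethyl)-5-[2-(4-benzyloxy-5-methyl-2-oxo-2H-pyran-6-yl)ethyl]phenyl]butan-1-one | CCCC(=O)c1c(OCc2ccccc2)c(CBr)c(OCc2ccccc2)c(CCC2=C(C)C(OCc3ccccc3)=CC(=O)O2)c1OCc1ccccc1 | intermediate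
18 | 1-[2,4,6-tris(benzyloxy)-3,5-bis[2-(4-benzyloxy-5-methyl-2-oxo-2H-pyran-6-yl)ethyl]phenyl]butan-1-one | CCCC(=O)c1c(OCc2ccccc2)c(CCC2=C(C)C(OCc3ccccc3)=CC(=O)O2)c(OCc2ccccc2)c(CCC2=C(C)C(OCc3ccccc3)=CC(=O)O2)c1OCc1ccccc1 | intermediate
19 | 1-[2,4,6-tris(benzyloxy)-3,5-bis[(5E)-5,7-bis(benzyloxy)-4-methyl-3,7-dioxohept-5-en-1-yl]phenyl]butan-1-one (methine centres unspecified) | CCCC(=O)c1c(OCc2ccccc2)c(CCC(=O)C(C)/C(OCc2ccccc2)=C\C(=O)OCc2ccccc2)c(OCc2ccccc2)c(CCC(=O)C(C)/C(OCc2ccccc2)=C\C(=O)OCc2ccccc2)c1OCc1ccccc1 | intermediate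
20 | 1-[2,4,6-tris(benzyloxy)-3,5-bis[(4-benzyloxy-2,6-dihydroxy-3-methylphenyl)methyl]phenyl]butan-1-one | CCCC(=O)c1c(OCc2ccccc2)c(Cc2c(O)c(C)c(OCc3ccccc3)cc2O)c(OCc2ccccc2)c(Cc2c(O)c(C)c(OCc3ccccc3)cc2O)c1OCc1ccccc1 | intermediate
21 | bis(difluoroboron) chelate of 22 (each BF2 bridges the butanoyl oxygen and the neighbouring phenol oxygen of a terminal ring) | CCCC(=O)c1c(OCc2ccccc2)c(Cc2c(O)c(C)c(OCc3ccccc3)c3c2O[B-](F)(F)[O+]=C3CCC)c(OCc2ccccc2)c(Cc2c(O)c(C)c(OCc3ccccc3)c3c2O[B-](F)(F)[O+]=C3CCC)c1OCc1ccccc1 | intermediate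
22 | 1-[2,4,6-tris(benzyloxy)-3,5-bis[(4-benzyloxy-3-butanoyl-2,6-dihydroxy-5-methylphenyl)methyl]phenyl]butan-1-one | CCCC(=O)c1c(OCc2ccccc2)c(Cc2c(O)c(C)c(OCc3ccccc3)c(C(=O)CCC)c2O)c(OCc2ccccc2)c(Cc2c(O)c(C)c(OCc3ccccc3)c(C(=O)CCC)c2O)c1OCc1ccccc1 | intermediate
23 | 1-[2,4,6-tris(benzyloxy)-3-[(4-benzyloxy-3-butanoyl-2,6-dihydroxy-5-methylphenyl)methyl]-5-[(4-benzyloxy-3-butanoyl-2-hydroxy-5,5-dimethyl-6-oxocyclohexa-1,3-dien-1-yl)methyl]phenyl]butan-1-one | CCCC(=O)c1c(OCc2ccccc2)c(CC2=C(O)C(C(=O)CCC)=C(OCc3ccccc3)C(C)(C)C2=O)c(OCc2ccccc2)c(Cc2c(O)c(C)c(OCc3ccccc3)c(C(=O)CCC)c2O)c1OCc1ccccc1 | intermediate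
24 | CNP0086105.0, 2-butanoyl-4-[[3-butanoyl-5-[(3-butanoyl-2,4,6-trihydroxy-5-methylphenyl)methyl]-2,4,6-trihydroxyphenyl]methyl]-3,5-dihydroxy-6,6-dimethylcyclohexa-2,4-dien-1-one (achiral) | CCCC(=O)C1=C(O)C(Cc2c(O)c(Cc3c(O)c(C)c(O)c(C(=O)CCC)c3O)c(O)c(C(=O)CCC)c2O)=C(O)C(C)(C)C1=O | target

Total step count: 13.
Longest linear sequence: 10 steps (phloroglucinol 7 to target 24, steps 4 to 13); the pyrone branch (steps 1 to 3) joins at step 9.

Steps most likely to fail

Step 10 (twofold pyrone-to-arene isomerisation). The alkoxide may attack the ketone of the ring-opened ester and cut the chain by a vinylogous retro-Claisen cleavage. Re-closure to the lactone may outrun C-acylation, the enoate may lose its geometry, or only one arm may react. In that case the terminal rings would be brought in ready-made by phenoxide C-benzylation. Commercial 2-methylbenzene-1,3,5-triol (Cc1c(O)cc(O)cc1O) would be acylated with butyryl chloride 8 (AlCl3, PhNO2) to 1-(2,4,6-trihydroxy-3-methylphenyl)butan-1-one F1. Its phenoxide (NaOMe, MeOH, 0 °C) would be alkylated on its single free ring carbon by both benzylic bromides of 15 to give 1-[2,4,6-tris(benzyloxy)-3,5-bis[(3-butanoyl-2,4,6-trihydroxy-5-methylphenyl)methyl]phenyl]butan-1-one F2. One equivalent of MeI with NaOMe would then methylate one free terminal ring at its methyl-bearing carbon to give 2-butanoyl-4-[[2,4,6-tris(benzyloxy)-3-butanoyl-5-[(3-butanoyl-2,4,6-trihydroxy-5-methylphenyl)methyl]phenyl]methyl]-3,5-dihydroxy-6,6-dimethylcyclohexa-2,4-dien-1-one F3. Hydrogenolysis of its three benzyl ethers (H2, Pd/C) would give the target. This fallback sets out from 15 and returns to the route at 24.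

Step 12 (single dearomative methylation). The phenoxide may react on oxygen, the methyl group may enter at the bridge-bearing carbon, both terminal rings may be methylated, or methoxide may exchange the new enol benzyl ether. In that case the protecting groups would be removed first: hydrogenolysis of 22 (H2, Pd/C) would give 1-[3,5-bis[(3-butanoyl-2,4,6-trihydroxy-5-methylphenyl)methyl]-2,4,6-trihydroxyphenyl]butan-1-one F4. Its terminal rings are fully free acylphloroglucinols, the substrates on which MeI and NaOMe are known to build the gem-dimethyl triketone ring. A short reaction at 0 °C with one equivalent of MeI would limit base-induced exchange of the methylene bridges, and the target would be separated from unchanged F4 and the doubly methylated product on acid-buffered silica or by reversed-phase chromatography. This fallback sets out from 22 and returns at 24.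

Step 9 (double alkylation with the lithiated pyrone). The carbanion may take a proton from the butanoyl α-methylene, metalation may occur at C-3 and not at the 6-methyl group, or the mono-adduct may be alkylated again at its newly acidified methylene. In that case the C–C bonds would be made by carbonyl addition and the arms saturated afterwards. Lithiated pyrone 16 would be added at −78 °C to the two aldehyde groups of 13 to give 1-[2,4,6-tris(benzyloxy)-3,5-bis[2-(4-benzyloxy-5-methyl-2-oxo-2H-pyran-6-yl)-1-hydroxyethyl]phenyl]butan-1-one F5 as a diastereomer mixture. Mesylation and elimination (MsCl, Et3N, then DBU) would give the bis-styrylpyrone 1-[2,4,6-tris(benzyloxy)-3,5-bis[(E)-2-(4-benzyloxy-5-methyl-2-oxo-2H-pyran-6-yl)ethenyl]phenyl]butan-1-one F6. Hydrogenation of the two exocyclic alkenes over Pd/C poisoned with diphenyl sulfide, which leaves benzyl ethers, the aryl ketone and the pyrone rings intact, would give 18. This fallback sets out from 13 (with 6 by way of 16) and returns at 18.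

Further compounds
F1 | step 10 | 1-(2,4,6-trihydroxy-3-methylphenyl)butan-1-one | CCCC(=O)c1c(O)cc(O)c(C)c1O
F2 | step 10 | 1-[2,4,6-tris(benzyloxy)-3,5-bis[(3-butanoyl-2,4,6-trihydroxy-5-methylphenyl)methyl]phenyl]butan-1-one | CCCC(=O)c1c(OCc2ccccc2)c(Cc2c(O)c(C)c(O)c(C(=O)CCC)c2O)c(OCc2ccccc2)c(Cc2c(O)c(C)c(O)c(C(=O)CCC)c2O)c1OCc1ccccc1
F3 | step 10 | 2-butanoyl-4-[[2,4,6-tris(benzyloxy)-3-butanoyl-5-[(3-butanoyl-2,4,6-trihydroxy-5-methylphenyl)methyl]phenyl]methyl]-3,5-dihydroxy-6,6-dimethylcyclohexa-2,4-dien-1-one | CCCC(=O)c1c(OCc2ccccc2)c(CC2=C(O)C(C)(C)C(=O)C(C(=O)CCC)=C2O)c(OCc2ccccc2)c(Cc2c(O)c(C)c(O)c(C(=O)CCC)c2O)c1OCc1ccccc1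
F4 | step 12 | 1-[3,5-bis[(3-butanoyl-2,4,6-trihydroxy-5-methylphenyl)methyl]-2,4,6-trihydroxyphenyl]butan-1-one | CCCC(=O)c1c(O)c(Cc2c(O)c(C)c(O)c(C(=O)CCC)c2O)c(O)c(Cc2c(O)c(C)c(O)c(C(=O)CCC)c2O)c1O
F5 | step 9 | 1-[2,4,6-tris(benzyloxy)-3,5-bis[2-(4-benzyloxy-5-methyl-2-oxo-2H-pyran-6-yl)-1-hydroxyethyl]phenyl]butan-1-one (diastereomer mixture) | CCCC(=O)c1c(OCc2ccccc2)c(C(O)CC2=C(C)C(OCc3ccccc3)=CC(=O)O2)c(OCc2ccccc2)c(C(O)CC2=C(C)C(OCc3ccccc3)=CC(=O)O2)c1OCc1ccccc1
F6 | step 9 | 1-[2,4,6-tris(benzyloxy)-3,5-bis[(E)-2-(4-benzyloxy-5-methyl-2-oxo-2H-pyran-6-yl)ethenyl]phenyl]butan-1-one | CCCC(=O)c1c(OCc2ccccc2)c(/C=C/C2=C(C)C(OCc3ccccc3)=CC(=O)O2)c(OCc2ccccc2)c(/C=C/C2=C(C)C(OCc3ccccc3)=CC(=O)O2)c1OCc1ccccc1
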